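**Strategy.** The amide N–CH(CH2OMe)–CH(OH) unit between the lipid carbonyl and C2 of the cyclohexenone is read as a hydrolysed cis-2-oxazoline whose C2 is the amide carbon. Its C4–C5 bond, between the nitrogen-bearing and the oxygen-bearing carbon, is formed by a chiral aluminium-catalysed formal [3+2] addition of a 2-alkyl-5-methoxyoxazole (fragment 1, the complete lipid amide of glycine methyl ester in cyclodehydrated form) to a cyclohexenecarbaldehyde (fragment 2) that carries all ring stereocentres, its ketone masked as a silyl ether. One operation unites both halves, sets both new stereocentres (cis-oxazoline = anti amino alcohol) and protects N and O until the enone is unveiled; ester reduction, O-methylation and hydrolysis finish.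

Key step: step 20

Remark on the chemistry: the antipodes of the chiral reagents and ligand in steps 3, 12 and 20 are named for the sense of induction expected by analogy and would be exchanged for their mirror images if a model run showed the opposite sense. A model run would also show which ligand enantiomer step 1 needs. Acetate 11 is carried as a mixture of C3 epimers because that centre is destroyed in step 7. The ring carbinol created in step 17 is temporary and is oxidised in step 24. TBS = tert-butyldimethylsilyl, Ipc = isopinocampheyl.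

**Fragment 1: the lipid oxazole**

Step 1
Reactants: 1 methyl (E)-but-2-enoate; 2 n-heptylmagnesium bromide
Product: 3 methyl (3S)-3-methyldecanoate
Conditions: CuI (copper iodide, 2 mol %), Tol-BINAP (3 mol %, enantiomer giving the 3S ester), t-BuOMe, −40 °C; 1 M HCl quench
Reagents that add atoms: none
Why: Copper-catalysed asymmetric conjugate addition of a Grignard reagent to an (E)-enoate, in which the Tol-BINAP–copper complex differentiates the enoate faces and sets the methyl-bearing stereocentre (C9 of the acid).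

Step 2
Reactants: 3 methyl (3S)-3-methyldecanoate
Product: 4 (3S)-3-methyldecanal
Conditions: i-Bu2AlH (1.1 equiv), CH2Cl2, −78 °C; Rochelle salt work-up
Reagents that add atoms: none
Why: Partial ester reduction with i-Bu2AlH at −78 °C stops at the aluminium hemiacetal, which gives the aldehyde on work-up without touching the β-stereocentre.

Step 3
Reactants: 4 (3S)-3-methyldecanal
Product: 6 (4S,6S)-6-methyltridec-1-en-4-ol, via O-borinate 5 (not isolated)
Conditions: (−)-Ipc2B(allyl) [from (−)-Ipc2BOMe and CH2=CHCH2MgBr, Et2O, 0 °C → rt], Et2O, −78 °C; then NaOH, H2O2, rt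
Reagents that add atoms: allylmagnesium bromide, C=CC[Mg]Br, delivered as (−)-B-allylbis(isopinocampheyl)borane, C=CCB([C@@H]1C[C@@H]2C[C@H]([C@H]1C)C2(C)C)[C@@H]1C[C@@H]2C[C@H]([C@H]1C)C2(C)C
Why: Brown allylboration through a closed chair transition state, in which the isopinocampheyl groups derived from (+)-α-pinene direct the allyl group to the Si face of the aldehyde and override the remote β-methyl group, setting the carbinol centre (C7 of the acid).

Step 4
Reactants: 6 (4S,6S)-6-methyltridec-1-en-4-ol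
Product: 7 (4S,6S)-4-methoxy-6-methyltridec-1-ene
Conditions: NaH, MeI, THF/DMF, 0 °C → rt
Reagents that add atoms: iodomethane, IC
Why: Williamson etherification of the sodium alkoxide with methyl iodide, which touches no stereocentre.

Step 5
Reactants: 7 (4S,6S)-4-methoxy-6-methyltridec-1-ene
Product: 9 (3R,5S)-3-methoxy-5-methyldodecanal, via ozonide 8 (not isolated)
Conditions: O3, CH2Cl2, −78 °C; then PPh3, −78 °C → rt
Reagents that add atoms: ozone, [O-][O+]=O
Why: Ozonolysis of the only alkene and reductive cleavage of the ozonide give the β-methoxy aldehyde under neutral conditions that avoid β-elimination.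

Step 6
Reactants: 9 (3R,5S)-3-methoxy-5-methyldodecanal
Product: 11 (5R,7S)-5-methoxy-7-methyltetradec-1-en-3-yl acetate (C3 epimers), via bromomagnesium alkoxide 10 (not isolated)
Conditions: CH2=CHMgBr, THF, −78 °C; then Ac2O, −78 °C → rt
Reagents that add atoms: vinylmagnesium bromide, C=C[Mg]Br; acetic anhydride, CC(=O)OC(C)=O
Why: Grignard 1,2-addition to the aldehyde and acylation of the magnesium alkoxide in the same flask; the new carbinol centre is left uncontrolled because step 7 destroys it.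

Step 7
Reactants: 11 (5R,7S)-5-methoxy-7-methyltetradec-1-en-3-yl acetate
Product: 14 (4E,7R,9S)-7-methoxy-9-methylhexadec-4-enoic acid, via silyl ketene acetal 12 (not isolated), via trimethylsilyl ester 13 (not isolated)
Conditions: LiN(i-Pr)2, Me3SiCl, THF, −78 °C → 65 °C; then 1 M HCl
Reagents that add atoms: none
Why: Ireland–Claisen rearrangement of the acetate silyl ketene acetal through a chair transition state with the carbinol substituent equatorial, which should give the (E)-4-enoic acid and turns the carbinol carbon into C5 of the alkene.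

Step 8
Reactants: 14 (4E,7R,9S)-7-methoxy-9-methylhexadec-4-enoic acid; 15 glycine methyl ester hydrochloride
Product: 16 methyl N-[(4E,7R,9S)-7-methoxy-9-methylhexadec-4-enoyl]glycinate
Conditions: EDC·HCl, HOBt, i-Pr2NEt, CH2Cl2, 0 °C → rt
Reagents that add atoms: none
Why: Carbodiimide-mediated amide coupling of the acid with the glycine ester through its hydroxybenzotriazole ester.

Step 9
Reactants: 16 methyl N-[(4E,7R,9S)-7-methoxy-9-methylhexadec-4-enoyl]glycinate
Product: 17 5-methoxy-2-[(3E,6R,8S)-6-methoxy-8-methylpentadec-3-en-1-yl]-1,3-oxazole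
Conditions: PPh3, I2, Et3N, CH2Cl2, 0 °C → rt
Reagents that add atoms: none
Why: Robinson–Gabriel-type cyclodehydration, in which the iodophosphonium salt activates the amide oxygen, the ester carbonyl oxygen closes on the imidoyl carbon and loss of the C4 proton gives the aromatic 5-methoxyoxazole.

**Fragment 2: the ring aldehyde**

Step 10
Reactants: 18 methyl 3-hydroxy-2,2-dimethylpropanoate
Product: 19 3-hydroxy-N-methoxy-N,2,2-trimethylpropanamide
Conditions: MeNH(OMe)·HCl, i-PrMgCl, THF, −20 → 0 °C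
Reagents that add atoms: N,O-dimethylhydroxylamine hydrochloride, CNOC.Cl
Why: The magnesium amide of N,O-dimethylhydroxylamine converts the methyl ester into the Weinreb amide while the alcohol is held as its magnesium alkoxide.

Step 11
Reactants: 19 3-hydroxy-N-methoxy-N,2,2-trimethylpropanamide
Product: 20 N-methoxy-N,2,2-trimethyl-3-oxopropanamide
Conditions: TEMPO (cat.), PhI(OAc)2, CH2Cl2, rt
Reagents that add atoms: none
Why: Oxoammonium (TEMPO) oxidation of the primary alcohol with PhI(OAc)2 as terminal oxidant gives the non-enolisable aldehyde.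

Step 12
Reactants: 20 N-methoxy-N,2,2-trimethyl-3-oxopropanamide
Product: 22 (3R,4S)-3-hydroxy-N-methoxy-N,2,2,4-trimethylhex-5-enamide, via O-borinate 21 (not isolated)
Conditions: cis-2-butene, n-BuLi, KOt-Bu, THF, −78 → −45 °C; (+)-Ipc2BOMe, −78 °C; BF3·OEt2; then 20, −78 °C; then NaOH, H2O2
Reagents that add atoms: cis-but-2-ene, C/C=C\C, delivered as (Z)-crotylbis(isopinocampheyl)borane, C/C=C\CB([C@H]1C[C@H]2C[C@@H]([C@@H]1C)C2(C)C)[C@H]1C[C@H]2C[C@@H]([C@@H]1C)C2(C)C
Why: Brown (Z)-crotylboration through a chair transition state, in which the (Z)-crotyl geometry gives the syn methyl/hydroxyl pair and the isopinocampheyl groups derived from (−)-α-pinene direct attack to the Re face, setting both ring stereocentres (C4 and C5 of the cyclohexenone).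

Step 13
Reactants: 22 (3R,4S)-3-hydroxy-N-methoxy-N,2,2,4-trimethylhex-5-enamide
Product: 23 (3R,4S)-3-[(tert-butyldimethylsilyl)oxy]-N-methoxy-N,2,2,4-trimethylhex-5-enamide
Conditions: t-BuMe2SiOTf, 2,6-lutidine, CH2Cl2, −78 → 0 °C
Reagents that add atoms: tert-butyldimethylsilyl triflate, CC(C)(C)[Si](C)(C)OS(=O)(=O)C(F)(F)F
Why: Silylation of the hindered secondary alcohol with the silyl triflate blocks retro-aldol and oxa-Michael pathways in the following steps.

Step 14
Reactants: 23 (3R,4S)-3-[(tert-butyldimethylsilyl)oxy]-N-methoxy-N,2,2,4-trimethylhex-5-enamide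
Product: 24 (5R,6S)-5-[(tert-butyldimethylsilyl)oxy]-4,4,6-trimethylocta-1,7-dien-3-one
Conditions: CH2=CHMgBr, THF, 0 °C → rt; cold 1 M HCl quench
Reagents that add atoms: vinylmagnesium bromide, C=C[Mg]Br
Why: Addition of the vinyl Grignard reagent to the Weinreb amide gives a stable magnesium chelate that releases the vinyl ketone only on acidic work-up, so over-addition is avoided.

Step 15
Reactants: 24 (5R,6S)-5-[(tert-butyldimethylsilyl)oxy]-4,4,6-trimethylocta-1,7-dien-3-one
Product: 25 (4S,5R)-5-[(tert-butyldimethylsilyl)oxy]-4,6,6-trimethylcyclohex-2-en-1-one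
Conditions: second-generation Grubbs catalyst (H2IMes)(PCy3)Cl2Ru=CHPh (3 mol %), CH2Cl2, 40 °C
Reagents that add atoms: none
Why: Ring-closing metathesis of the vinyl ketone and the terminal alkene closes the six-membered enone, helped by the gem-dimethyl group, with loss of ethene.

Step 16
Reactants: 25 (4S,5R)-5-[(tert-butyldimethylsilyl)oxy]-4,6,6-trimethylcyclohex-2-en-1-one
Product: 26 (4S,5R)-5-[(tert-butyldimethylsilyl)oxy]-2-iodo-4,6,6-trimethylcyclohex-2-en-1-one
Conditions: I2, pyridine, CH2Cl2, 0 °C → rt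
Reagents that add atoms: iodine, [I][I]
Why: α-Iodination of the enone by conjugate addition of pyridine, iodination of the enolate and elimination (Johnson iodination).

Step 17
Reactants: 26 (4S,5R)-5-[(tert-butyldimethylsilyl)oxy]-2-iodo-4,6,6-trimethylcyclohex-2-en-1-one
Product: 27 (1R,4S,5R)-5-[(tert-butyldimethylsilyl)oxy]-2-iodo-4,6,6-trimethylcyclohex-2-en-1-ol
Conditions: NaBH4, CeCl3·7H2O, MeOH, −78 → −20 °C
Reagents that add atoms: none
Why: Luche 1,2-reduction, in which hydride adds anti to the axial methyl of the gem-dimethyl carbon in the half-chair with both ring substituents equatorial, so the carbinol should form cis to the C5 silyloxy group.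

Step 18
Reactants: 27 (1R,4S,5R)-5-[(tert-butyldimethylsilyl)oxy]-2-iodo-4,6,6-trimethylcyclohex-2-en-1-ol
Product: 28 (1R,4S,5R)-1,5-bis[(tert-butyldimethylsilyl)oxy]-2-iodo-4,6,6-trimethylcyclohex-2-ene (locants of 27 kept)
Conditions: t-BuMe2SiOTf, 2,6-lutidine, CH2Cl2, 0 °C → rt
Reagents that add atoms: tert-butyldimethylsilyl triflate, CC(C)(C)[Si](C)(C)OS(=O)(=O)C(F)(F)F
Why: Silylation of the allylic alcohol masks the future ketone as a non-leaving silyl ether that tolerates organolithium and Lewis acid conditions.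

Step 19
Reactants: 28 (1R,4S,5R)-1,5-bis[(tert-butyldimethylsilyl)oxy]-2-iodo-4,6,6-trimethylcyclohex-2-ene
Product: 30 (3S,4R,6R)-4,6-bis[(tert-butyldimethylsilyl)oxy]-3,5,5-trimethylcyclohex-1-ene-1-carbaldehyde, via vinyllithium 29 (not isolated)
Conditions: t-BuLi (2.1 equiv), Et2O, −78 °C; then HCONMe2, −78 → 0 °C; H2O
Reagents that add atoms: N,N-dimethylformamide, CN(C)C=O
Why: Iodine–lithium exchange gives the vinyllithium, which is formylated by N,N-dimethylformamide; the second equivalent of t-BuLi destroys the tert-butyl iodide formed.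

**Union and endgame**

Step 20
Reactants: 17 5-methoxy-2-[(3E,6R,8S)-6-methoxy-8-methylpentadec-3-en-1-yl]-1,3-oxazole; 30 (3S,4R,6R)-4,6-bis[(tert-butyldimethylsilyl)oxy]-3,5,5-trimethylcyclohex-1-ene-1-carbaldehyde
Product: 32 methyl (4S,5S)-5-[(3S,4R,6R)-4,6-bis[(tert-butyldimethylsilyl)oxy]-3,5,5-trimethylcyclohex-1-en-1-yl]-2-[(3E,6R,8S)-6-methoxy-8-methylpentadec-3-en-1-yl]-4,5-dihydro-1,3-oxazole-4-carboxylate, via oxazolium alkoxide 31 (not isolated)
Conditions: [(R,R)-(salen)Al]SbF6 (10 mol %; salen = N,N′-bis(3,5-di-tert-butylsalicylidene)-trans-1,2-cyclohexanediamine dianion), 3 Å molecular sieves, toluene, −20 °C → rt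
Reagents that add atoms: none
Why: C4 of the 5-methoxyoxazole, the nucleophilic carbon of a cyclic O,N-ketene acetal of the N-acylglycine ester, adds to the aldehyde activated by the cationic aluminium Lewis acid to give oxazolium alkoxide 31, whose oxygen adds to C2 while the old C2–O1 bond breaks and the former ring oxygen becomes the ester carbonyl. The closest known reaction type is the Lewis-acid-catalysed formal [3+2] cycloaddition of 5-alkoxyoxazoles with aldehydes to 2-oxazoline-4-carboxylates, in its enantioselective, cis-selective (salen)aluminium-catalysed form. The new 4,5-dihydrooxazole ring is closed in a stepwise [3+2] mode: carbon–carbon bond first, then five-membered closure by O-attack on C2 of the oxazolium (addition–elimination at a cationic imidate carbon). The cis relation of the C4 ester and the C5 ring residue, which becomes the anti relation of N and OH in the open chain, is the kinetic preference of aluminium catalysts in this reaction, and the absolute configuration of both new centres (4S,5S) is set by the chiral salen ligand, which selects the aldehyde face. The step needs 1,2- instead of 1,4-addition and no second electrophile: the enal is α,β-disubstituted inside the ring and flanked by the C3 methyl and C6 silyloxy groups, the ring ketone is masked as a silyl ether, and neither partner has a free OH or NH. Base is excluded so that the cis-ester is not epimerised at C4.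

Step 21
Reactants: 32 methyl (4S,5S)-oxazoline-4-carboxylate
Product: 33 [(4R,5S)-5-[(3S,4R,6R)-4,6-bis[(tert-butyldimethylsilyl)oxy]-3,5,5-trimethylcyclohex-1-en-1-yl]-2-[(3E,6R,8S)-6-methoxy-8-methylpentadec-3-en-1-yl]-4,5-dihydro-1,3-oxazol-4-yl]methanol
Conditions: LiBH4, THF/MeOH, 0 °C
Reagents that add atoms: none
Why: Chemoselective ester reduction by LiBH4 at 0 °C, a non-basic hydride that leaves the oxazoline C=N bond and the cis relation at C4/C5 untouched.

Step 22
Reactants: 33 hydroxymethyl oxazoline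
Product: 34 (4R,5S)-5-[(3S,4R,6R)-4,6-bis[(tert-butyldimethylsilyl)oxy]-3,5,5-trimethylcyclohex-1-en-1-yl]-4-(methoxymethyl)-2-[(3E,6R,8S)-6-methoxy-8-methylpentadec-3-en-1-yl]-4,5-dihydro-1,3-oxazole
Conditions: NaH, MeI, THF, 0 °C → rt
Reagents that add atoms: iodomethane, IC
Why: Williamson etherification of the primary alkoxide, possible because the oxazoline has no acidic proton once the ester is reduced.

Step 23
Reactants: 34 methoxymethyl oxazoline
Product: 35 (4R,5S)-5-[(3S,4R,6R)-4,6-dihydroxy-3,5,5-trimethylcyclohex-1-en-1-yl]-4-(methoxymethyl)-2-[(3E,6R,8S)-6-methoxy-8-methylpentadec-3-en-1-yl]-4,5-dihydro-1,3-oxazole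
Conditions: Bu4NF, THF, 50 °C
Reagents that add atoms: none
Why: Fluoride cleaves both silyl ethers while the oxazoline, which still masks the side-chain nitrogen and oxygen, is inert to it.

Step 24
Reactants: 35 diol oxazoline
Product: 36 (4S,5R)-5-hydroxy-2-[(4R,5S)-4-(methoxymethyl)-2-[(3E,6R,8S)-6-methoxy-8-methylpentadec-3-en-1-yl]-4,5-dihydro-1,3-oxazol-5-yl]-4,6,6-trimethylcyclohex-2-en-1-one
Conditions: MnO2 (activated, excess), CH2Cl2, rt
Reagents that add atoms: none
Why: MnO2 oxidises only the allylic ring carbinol to the enone; the saturated C5 alcohol is not oxidised and the other allylic oxygen is locked in the oxazoline.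

Step 25
Reactants: 36 enone oxazoline
Product: 38 (4E,7R,9S)-N-[(1S,2R)-1-hydroxy-1-[(3S,4R)-4-hydroxy-3,5,5-trimethyl-6-oxocyclohex-1-en-1-yl]-3-methoxypropan-2-yl]-7-methoxy-9-methylhexadec-4-enamide, via O-acyl ammonium chloride 37 (not isolated)
Conditions: 1 M aq. HCl, THF, 0 °C → rt; then aq. NaHCO3 to pH 8, rt
Reagents that add atoms: water, O
Why: Acid-catalysed hydrolysis adds water to C2 of the oxazoline and opens it to the O-acyl ammonium salt, and at pH 8 the free amine takes over the acyl group by a five-membered O-to-N shift; no bond to either stereocentre is broken, so both are retained.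

**Compound list**

1 | methyl (E)-but-2-enoate | C/C=C/C(=O)OC | starting material
2 | n-heptylmagnesium bromide | CCCCCCC[Mg]Br | starting material
3 | methyl (3S)-3-methyldecanoate | CCCCCCC[C@H](C)CC(=O)OC | intermediate
4 | (3S)-3-methyldecanal | CCCCCCC[C@H](C)CC=O | intermediate
5 | O-[bis(isopinocampheyl)boryl] ether of 6 (not isolated) | CCCCCCC[C@H](C)C[C@H](CC=C)OB([C@@H]1C[C@@H]2C[C@H]([C@H]1C)C2(C)C)[C@@H]1C[C@@H]2C[C@H]([C@H]1C)C2(C)C | intermediate
6 | (4S,6S)-6-methyltridec-1-en-4-ol | CCCCCCC[C@H](C)C[C@H](CC=C)O | intermediate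
7 | (4S,6S)-4-methoxy-6-methyltridec-1-ene | CCCCCCC[C@H](C)C[C@H](CC=C)OC | intermediate
8 | secondary ozonide (1,2,4-trioxolane) of 7 (not isolated) | CCCCCCC[C@H](C)C[C@H](CC1OCOO1)OC | intermediate
9 | (3R,5S)-3-methoxy-5-methyldodecanal | CCCCCCC[C@H](C)C[C@H](CC=O)OC | intermediate
10 | bromomagnesium (5R,7S)-5-methoxy-7-methyltetradec-1-en-3-olate, C3 epimers (not isolated) | CCCCCCC[C@H](C)C[C@H](CC([O-])C=C)OC.[Mg+2].[Br-] | intermediate
11 | (5R,7S)-5-methoxy-7-methyltetradec-1-en-3-yl acetate, C3 epimers | CCCCCCC[C@H](C)C[C@H](CC(OC(C)=O)C=C)OC | intermediate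
12 | trimethylsilyl ketene acetal of 11 (not isolated) | CCCCCCC[C@H](C)C[C@H](CC(OC(=C)O[Si](C)(C)C)C=C)OC | intermediate
13 | trimethylsilyl (4E,7R,9S)-7-methoxy-9-methylhexadec-4-enoate (not isolated) | CCCCCCC[C@H](C)C[C@H](C/C=C/CCC(=O)O[Si](C)(C)C)OC | intermediate
14 | (4E,7R,9S)-7-methoxy-9-methylhexadec-4-enoic acid | CCCCCCC[C@H](C)C[C@H](C/C=C/CCC(=O)O)OC | intermediate
15 | glycine methyl ester hydrochloride | COC(=O)CN.Cl | starting material
16 | methyl N-[(4E,7R,9S)-7-methoxy-9-methylhexadec-4-enoyl]glycinate | CCCCCCC[C@H](C)C[C@H](C/C=C/CCC(=O)NCC(=O)OC)OC | intermediate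
17 | 5-methoxy-2-[(3E,6R,8S)-6-methoxy-8-methylpentadec-3-en-1-yl]-1,3-oxazole | CCCCCCC[C@H](C)C[C@H](C/C=C/CCc1ncc(OC)o1)OC | intermediate
18 | methyl 3-hydroxy-2,2-dimethylpropanoate | COC(=O)C(C)(C)CO | starting material
19 | 3-hydroxy-N-methoxy-N,2,2-trimethylpropanamide | CON(C)C(=O)C(C)(C)CO | intermediate
20 | N-methoxy-N,2,2-trimethyl-3-oxopropanamide | CON(C)C(=O)C(C)(C)C=O | intermediate
21 | O-[bis(isopinocampheyl)boryl] ether of 22 (not isolated) | C=C[C@H](C)[C@@H](OB([C@H]1C[C@H]2C[C@@H]([C@@H]1C)C2(C)C)[C@H]1C[C@H]2C[C@@H]([C@@H]1C)C2(C)C)C(C)(C)C(=O)N(C)OC | intermediate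
22 | (3R,4S)-3-hydroxy-N-methoxy-N,2,2,4-trimethylhex-5-enamide | C=C[C@H](C)[C@@H](O)C(C)(C)C(=O)N(C)OC | intermediate
23 | (3R,4S)-3-[(tert-butyldimethylsilyl)oxy]-N-methoxy-N,2,2,4-trimethylhex-5-enamide | C=C[C@H](C)[C@@H](O[Si](C)(C)C(C)(C)C)C(C)(C)C(=O)N(C)OC | intermediate
24 | (5R,6S)-5-[(tert-butyldimethylsilyl)oxy]-4,4,6-trimethylocta-1,7-dien-3-one | C=C[C@H](C)[C@@H](O[Si](C)(C)C(C)(C)C)C(C)(C)C(=O)C=C | intermediate
25 | (4S,5R)-5-[(tert-butyldimethylsilyl)oxy]-4,6,6-trimethylcyclohex-2-en-1-one | C1=C[C@H](C)[C@@H](O[Si](C)(C)C(C)(C)C)C(C)(C)C1=O | intermediate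
26 | (4S,5R)-5-[(tert-butyldimethylsilyl)oxy]-2-iodo-4,6,6-trimethylcyclohex-2-en-1-one | IC1=C[C@H](C)[C@@H](O[Si](C)(C)C(C)(C)C)C(C)(C)C1=O | intermediate
27 | (1R,4S,5R)-5-[(tert-butyldimethylsilyl)oxy]-2-iodo-4,6,6-trimethylcyclohex-2-en-1-ol | IC1=C[C@H](C)[C@@H](O[Si](C)(C)C(C)(C)C)C(C)(C)[C@H]1O | intermediate
28 | (1R,4S,5R)-1,5-bis[(tert-butyldimethylsilyl)oxy]-2-iodo-4,6,6-trimethylcyclohex-2-ene (locants of 27) | IC1=C[C@H](C)[C@@H](O[Si](C)(C)C(C)(C)C)C(C)(C)[C@H]1O[Si](C)(C)C(C)(C)C | intermediate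
29 | vinyllithium from 28 (not isolated) | [Li]C1=C[C@H](C)[C@@H](O[Si](C)(C)C(C)(C)C)C(C)(C)[C@H]1O[Si](C)(C)C(C)(C)C | intermediate
30 | (3S,4R,6R)-4,6-bis[(tert-butyldimethylsilyl)oxy]-3,5,5-trimethylcyclohex-1-ene-1-carbaldehyde | O=CC1=C[C@H](C)[C@@H](O[Si](C)(C)C(C)(C)C)C(C)(C)[C@H]1O[Si](C)(C)C(C)(C)C | intermediate
31 | 4H-oxazolium alkoxide from C4 addition of 17 to 30 (not isolated, aluminium-bound) | CCCCCCC[C@H](C)C[C@H](C/C=C/CCC1=N[C@@H]([C@@H]([O-])C2=C[C@H](C)[C@@H](O[Si](C)(C)C(C)(C)C)C(C)(C)[C@H]2O[Si](C)(C)C(C)(C)C)C(OC)=[O+]1)OC | intermediate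
32 | methyl (4S,5S)-5-[(3S,4R,6R)-4,6-bis[(tert-butyldimethylsilyl)oxy]-3,5,5-trimethylcyclohex-1-en-1-yl]-2-[(3E,6R,8S)-6-methoxy-8-methylpentadec-3-en-1-yl]-4,5-dihydro-1,3-oxazole-4-carboxylate | CCCCCCC[C@H](C)C[C@H](C/C=C/CCC1=N[C@H](C(=O)OC)[C@@H](O1)C2=C[C@H](C)[C@@H](O[Si](C)(C)C(C)(C)C)C(C)(C)[C@H]2O[Si](C)(C)C(C)(C)C)OC | intermediate
33 | [(4R,5S)-5-[(3S,4R,6R)-4,6-bis[(tert-butyldimethylsilyl)oxy]-3,5,5-trimethylcyclohex-1-en-1-yl]-2-[(3E,6R,8S)-6-methoxy-8-methylpentadec-3-en-1-yl]-4,5-dihydro-1,3-oxazol-4-yl]methanol | CCCCCCC[C@H](C)C[C@H](C/C=C/CCC1=N[C@H](CO)[C@@H](O1)C2=C[C@H](C)[C@@H](O[Si](C)(C)C(C)(C)C)C(C)(C)[C@H]2O[Si](C)(C)C(C)(C)C)OC | intermediate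
34 | (4R,5S)-5-[(3S,4R,6R)-4,6-bis[(tert-butyldimethylsilyl)oxy]-3,5,5-trimethylcyclohex-1-en-1-yl]-4-(methoxymethyl)-2-[(3E,6R,8S)-6-methoxy-8-methylpentadec-3-en-1-yl]-4,5-dihydro-1,3-oxazole | CCCCCCC[C@H](C)C[C@H](C/C=C/CCC1=N[C@H](COC)[C@@H](O1)C2=C[C@H](C)[C@@H](O[Si](C)(C)C(C)(C)C)C(C)(C)[C@H]2O[Si](C)(C)C(C)(C)C)OC | intermediate
35 | (4R,5S)-5-[(3S,4R,6R)-4,6-dihydroxy-3,5,5-trimethylcyclohex-1-en-1-yl]-4-(methoxymethyl)-2-[(3E,6R,8S)-6-methoxy-8-methylpentadec-3-en-1-yl]-4,5-dihydro-1,3-oxazole | CCCCCCC[C@H](C)C[C@H](C/C=C/CCC1=N[C@H](COC)[C@@H](O1)C2=C[C@H](C)[C@@H](O)C(C)(C)[C@H]2O)OC | intermediate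
36 | (4S,5R)-5-hydroxy-2-[(4R,5S)-4-(methoxymethyl)-2-[(3E,6R,8S)-6-methoxy-8-methylpentadec-3-en-1-yl]-4,5-dihydro-1,3-oxazol-5-yl]-4,6,6-trimethylcyclohex-2-en-1-one | CCCCCCC[C@H](C)C[C@H](C/C=C/CCC1=N[C@H](COC)[C@@H](O1)C2=C[C@H](C)[C@@H](O)C(C)(C)C2=O)OC | intermediate
37 | (1S,2R)-2-ammonio-1-[(3S,4R)-4-hydroxy-3,5,5-trimethyl-6-oxocyclohex-1-en-1-yl]-3-methoxypropyl (4E,7R,9S)-7-methoxy-9-methylhexadec-4-enoate chloride (not isolated) | CCCCCCC[C@H](C)C[C@H](C/C=C/CCC(=O)O[C@H]([C@@H](COC)[NH3+])C1=C[C@H](C)[C@@H](O)C(C)(C)C1=O)OC.[Cl-] | intermediate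
38 | (4E,7R,9S)-N-[(1S,2R)-1-hydroxy-1-[(3S,4R)-4-hydroxy-3,5,5-trimethyl-6-oxocyclohex-1-en-1-yl]-3-methoxypropan-2-yl]-7-methoxy-9-methylhexadec-4-enamide | CCCCCCC[C@H](C)C[C@H](C/C=C/CCC(=O)N[C@H](COC)[C@@H](O)C1=C[C@H](C)[C@@H](O)C(C)(C)C1=O)OC | target

**Counts**

Total step count: 25.
Longest linear sequence: 16 steps (steps 10 to 19, then 20 to 25, from methyl 3-hydroxy-2,2-dimethylpropanoate).

**Steps most likely to fail**

Step 20 (key step). What may go wrong: the ligand may fail to override the neighbouring silyloxy stereocentre, so that the aldehyde face is poorly selected. The 2-alkyl oxazole is also less nucleophilic than the 2-aryl oxazoles usually used, so conjugate addition to the enal or equilibration of the cis-ester to the trans-ester could compete. Fallback: set out from aldehyde 30 and acid 14 and form the same carbon–carbon bond by an anti-selective catalytic asymmetric Henry reaction. Aldehyde 30 and 1-methoxy-2-nitroethane, with the heterobimetallic catalyst made from Nd5O(Oi-Pr)13, NaN(SiMe3)2 and a chiral amide-phenol ligand in THF at −40 °C, should give (1S,2R)-1-[(3S,4R,6R)-4,6-bis(silyloxy)-3,5,5-trimethylcyclohex-1-en-1-yl]-3-methoxy-2-nitropropan-1-ol F1. Reduction of the nitro group with Zn in AcOH/THF gives the amino alcohol F2. Coupling with acid 14 (EDC·HCl, HOBt) gives the hydroxy amide F3. Dehydrative cyclisation catalysed by MoO2(acac)2 in refluxing toluene, which activates the amide carbonyl and so retains the carbinol configuration, returns to the route at oxazoline 34.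

Step 25. What may go wrong: once the oxazoline is opened, the acyloxy group sits on an allylic carbon next to the enone, so it can be lost by addition–elimination before the acyl shift. The β-hydroxy ketone can also open by retro-aldol during the basic phase. Fallback: set out from oxazoline 34 and open the heterocycle before the enone exists. Hydrolysis of 34 (1 M HCl/THF at 0 °C, then NaHCO3) gives the hydroxy amide F3. Its side-chain hydroxyl is protected with 4-methoxybenzyl trichloroacetimidate and catalytic TfOH to give the 4-methoxybenzyl ether F7. Bu4NF gives the ring diol F8, MnO2 gives the enone 4-methoxybenzyl ether F9, and DDQ in CH2Cl2/pH 7 buffer removes the benzyl group and returns to the route at target 38.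

Step 9. What may go wrong: cyclodehydration of a glycinate that has no C4 substituent is slow, and the acid-labile 5-methoxyoxazole may hydrolyse back to 16 or decompose during isolation. Fallback: set out from aldehyde 9 and attach the lipid chain to a preformed, distillable oxazole. Horner–Wadsworth–Emmons reaction of 9 with triethyl phosphonoacetate (NaH, THF) gives ethyl (2E,5R,7S)-5-methoxy-7-methyltetradec-2-enoate F4. Reduction with i-Bu2AlH gives (2E,5R,7S)-5-methoxy-7-methyltetradec-2-en-1-ol F5, and CBr4/PPh3 gives (2E,5R,7S)-1-bromo-5-methoxy-7-methyltetradec-2-ene F6. Alkylation of 5-methoxy-2-(lithiomethyl)oxazole (from 5-methoxy-2-methyloxazole and LiNEt2, THF, −78 °C) with F6 returns to the route at oxazole 17.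

Further compounds
F1 | step 20 | (1S,2R)-1-[(3S,4R,6R)-4,6-bis[(tert-butyldimethylsilyl)oxy]-3,5,5-trimethylcyclohex-1-en-1-yl]-3-methoxy-2-nitropropan-1-ol | COC[C@@H]([N+](=O)[O-])[C@@H](O)C1=C[C@H](C)[C@@H](O[Si](C)(C)C(C)(C)C)C(C)(C)[C@H]1O[Si](C)(C)C(C)(C)C
F2 | step 20 | (1S,2R)-2-amino-1-[(3S,4R,6R)-4,6-bis[(tert-butyldimethylsilyl)oxy]-3,5,5-trimethylcyclohex-1-en-1-yl]-3-methoxypropan-1-ol | COC[C@@H](N)[C@@H](O)C1=C[C@H](C)[C@@H](O[Si](C)(C)C(C)(C)C)C(C)(C)[C@H]1O[Si](C)(C)C(C)(C)C
F3 | step 20 | (4E,7R,9S)-N-[(1S,2R)-1-[(3S,4R,6R)-4,6-bis[(tert-butyldimethylsilyl)oxy]-3,5,5-trimethylcyclohex-1-en-1-yl]-1-hydroxy-3-methoxypropan-2-yl]-7-methoxy-9-methylhexadec-4-enamide | CCCCCCC[C@H](C)C[C@H](C/C=C/CCC(=O)N[C@H](COC)[C@@H](O)C1=C[C@H](C)[C@@H](O[Si](C)(C)C(C)(C)C)C(C)(C)[C@H]1O[Si](C)(C)C(C)(C)C)OC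
F4 | step 9 | ethyl (2E,5R,7S)-5-methoxy-7-methyltetradec-2-enoate | CCCCCCC[C@H](C)C[C@H](C/C=C/C(=O)OCC)OC
F5 | step 9 | (2E,5R,7S)-5-methoxy-7-methyltetradec-2-en-1-ol | CCCCCCC[C@H](C)C[C@H](C/C=C/CO)OC
F6 | step 9 | (2E,5R,7S)-1-bromo-5-methoxy-7-methyltetradec-2-ene | CCCCCCC[C@H](C)C[C@H](C/C=C/CBr)OC
F7 | step 25 | 4-methoxybenzyl ether of F3 at the side-chain carbinol | CCCCCCC[C@H](C)C[C@H](C/C=C/CCC(=O)N[C@H](COC)[C@@H](OCc1ccc(OC)cc1)C1=C[C@H](C)[C@@H](O[Si](C)(C)C(C)(C)C)C(C)(C)[C@H]1O[Si](C)(C)C(C)(C)C)OC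
F8 | step 25 | ring diol from F7 | CCCCCCC[C@H](C)C[C@H](C/C=C/CCC(=O)N[C@H](COC)[C@@H](OCc1ccc(OC)cc1)C1=C[C@H](C)[C@@H](O)C(C)(C)[C@H]1O)OC
F9 | step 25 | 4-methoxybenzyl ether of target 38 at the side-chain carbinol | CCCCCCC[C@H](C)C[C@H](C/C=C/CCC(=O)N[C@H](COC)[C@@H](OCc1ccc(OC)cc1)C1=C[C@H](C)[C@@H](O)C(C)(C)C1=O)OC
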